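**Assumption:** the SMILES is taken at face value, i.e. (4S,5R,8R,9S,13S,14S) in halimane numbering (C18 = ester carbon and C19 = methyl on C4, C17 = methyl on C8, C20 = methyl on C9, C11–C16 = side chain), with H-5 on the face of the C8/C9 methyls and the ester on the face of the C9 side chain.

## Retrosynthetic overview

1. Target ⇐ Sharpless epoxidation of the 13E allylic alcohol (C13 and C14 set by the tartrate).
2. Hydroxy methyl ester ⇐ methanolysis of an 11-membered lactone that joins C18 (on C4) to O15.
3. Lactone ⇐ tethered (type 2) intramolecular Diels–Alder of a side-chain methacrylate onto the 1-vinylcyclohexene diene; ring A and the lactone ring form in one operation and C4 and C5 are set.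
4. Methacrylate/diene ⇐ B-alkyl Suzuki coupling (C12–C13), enol triflate vinylation (C10–C1), ketone carrying a C9 vinyl group.
5. Ketone ⇐ Cu-catalysed asymmetric methyl addition/aldol on 2-methylcyclohexenone (C8, C9). Ring order: B (purchased) → A plus macrolactone → lactone opened → epoxide.

## Route

Step 1
Reactants: 1 2-methylcyclohex-2-en-1-one
Product: 3 (2R,3R)-2-(1-hydroxyethyl)-2,3-dimethylcyclohexan-1-one, via dimethylaluminium enolate 2 (not isolated)
Conditions: Me3Al (1.4 equiv), CuTC (2 mol %), chiral phosphoramidite L* (4 mol %), Et2O, −30 °C; then MeCHO (3 equiv), −78 → −30 °C; aq. Rochelle salt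
Reagents that add atoms: trimethylaluminium C[Al](C)C; acetaldehyde CC=O
Why: Copper-catalysed asymmetric conjugate addition fixes C8 (3R) under ligand control (the ligand enantiomer that gives the 3R enolate is the one used), and the aluminium enolate then undergoes aldol addition anti to the pseudoaxial C3 methyl, so the two-carbon unit ends trans to that methyl and the two methyls cis (C9); the carbinol centre is removed in step 2.

Step 2
Reactants: 3 (2R,3R)-2-(1-hydroxyethyl)-2,3-dimethylcyclohexan-1-one
Product: 4 (2S,3R)-2-ethenyl-2,3-dimethylcyclohexan-1-one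
Conditions: Burgess reagent (2 equiv), PhMe, 80 °C
Reagents that add atoms: none
Why: Burgess dehydration is a syn (Ei) elimination that can only take a hydrogen from the methyl group because the other neighbour is quaternary, so the C9 vinyl group forms without touching C8 or C9.

Step 3
Reactants: 4 (2S,3R)-2-ethenyl-2,3-dimethylcyclohexan-1-one
Product: 6 (5R,6S)-6-ethenyl-5,6-dimethylcyclohex-1-en-1-yl trifluoromethanesulfonate, via potassium enolate 5 (not isolated)
Conditions: KHMDS (1.2 equiv), THF, −78 °C; PhNTf2 (1.3 equiv), −78 → 0 °C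
Reagents that add atoms: N-phenylbis(trifluoromethanesulfonimide) O=S(=O)(N(c1ccccc1)S(=O)(=O)C(F)(F)F)C(F)(F)F
Why: C2 is quaternary, so deprotonation and O-triflation (enol triflate formation) can occur only toward C6, giving the C10=C5 enol triflate regiospecifically.

Step 4
Reactants: 6 (5R,6S)-6-ethenyl-5,6-dimethylcyclohex-1-en-1-yl trifluoromethanesulfonate
Product: 7 (5R,6S)-1,6-diethenyl-5,6-dimethylcyclohex-1-ene
Conditions: CH2=CHB(pin) (1.5 equiv), Pd(dppf)Cl2 (5 mol %), K3PO4 (3 equiv), dioxane/H2O 5:1, 60 °C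
Reagents that add atoms: 2-ethenyl-4,4,5,5-tetramethyl-1,3,2-dioxaborolane C=CB1OC(C)(C)C(C)(C)O1
Why: Suzuki–Miyaura coupling of the alkenyl triflate with the vinylboronate gives the semicyclic 1,3-diene (C5=C10–C1=C2) with retention of the ring double bond; no stereocentre is involved.

Step 5
Reactants: 8 ethyl acetoacetate
Product: 10 ethyl (2E)-3-{[(trifluoromethyl)sulfonyl]oxy}but-2-enoate, via tetramethylammonium enolate 9 (not isolated)
Conditions: 25% aq. Me4NOH (5 equiv), Tf2O (2 equiv), hexanes, 5 °C
Reagents that add atoms: trifluoromethanesulfonic anhydride O=S(=O)(OS(=O)(=O)C(F)(F)F)C(F)(F)F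
Why: With the non-chelating tetramethylammonium counter-ion the acetoacetate enolate is O-triflated as the E isomer (OTf trans to the ester), a stereoselective enol triflate formation that later fixes the 13E geometry.

Step 6
Reactants: 7 (5R,6S)-1,6-diethenyl-5,6-dimethylcyclohex-1-ene; 10 ethyl (2E)-3-{[(trifluoromethyl)sulfonyl]oxy}but-2-enoate
Product: 12 ethyl (2E)-5-[(1S,6R)-2-ethenyl-1,6-dimethylcyclohex-2-en-1-yl]-3-methylpent-2-enoate, via B-alkyl-9-BBN adduct 11 (not isolated)
Conditions: 9-BBN (1.05 equiv), THF, 0 °C → rt; then 10 (1.2 equiv), Pd(dppf)Cl2 (5 mol %), 3 M aq. K3PO4 (3 equiv), DMF, rt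
Reagents that add atoms: none
Why: 9-BBN hydroborates the isolated monosubstituted C9 vinyl group much faster than the conjugated diene and puts boron on the terminal carbon, and the B-alkyl Suzuki–Miyaura coupling with the E enol triflate proceeds with retention to give the 13E trisubstituted alkene.

Step 7
Reactants: 12 ethyl (2E)-5-[(1S,6R)-2-ethenyl-1,6-dimethylcyclohex-2-en-1-yl]-3-methylpent-2-enoate
Product: 14 (2E)-5-[(1S,6R)-2-ethenyl-1,6-dimethylcyclohex-2-en-1-yl]-3-methylpent-2-en-1-yl 2-methylprop-2-enoate, via diisobutylaluminium alkoxide 13 (not isolated)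
Conditions: DIBAL-H (2.1 equiv), CH2Cl2, −78 → 0 °C; then pyridine, DMAP, methacrylic anhydride (4 equiv), BHT, 0 °C → rt
Reagents that add atoms: methacrylic anhydride C=C(C)C(=O)OC(=O)C(C)=C
Why: DIBAL-H reduces the conjugated ester 1,2 to the aluminium allyl alkoxide, which is acylated in the same flask by anhydride/DMAP (in situ acylation of an aluminium alkoxide, as in reductive acylation), so the dienophile is attached through the oxygen that the target keeps.

Step 8
Reactants: 14 (2E)-5-[(1S,6R)-2-ethenyl-1,6-dimethylcyclohex-2-en-1-yl]-3-methylpent-2-en-1-yl 2-methylprop-2-enoate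
Product: 15 (4S,5R,8R,9S,13E)-halima-1(10),13-dien-18,15-olide (ring A plus an 11-membered lactone from C18 to O15)
Conditions: PhMe (2 mM), BHT (10 mol %), 170–180 °C, sealed tube, 48 h
Reagents that add atoms: none
Why: Proposed new method: a macrocyclising type 2 intramolecular Diels–Alder in which the molecule's own O15–C18 ester is the tether; the methacrylate hangs from the β substituent of C9 and so reaches the s-cis diene from the β face with its carbonyl folded over C10 (endo), which bonds C4 to the ring terminus C5 in the normal "ortho" sense, leaves H-5 α and puts the ester carbon β (4S,5R) while ring A and the lactone close together; the closest known reaction types are ester-tethered type 2 intramolecular Diels–Alder reactions and macrocycle-forming intramolecular Diels–Alder reactions.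

Step 9
Reactants: 15 (4S,5R,8R,9S,13E)-halima-1(10),13-dien-18,15-olide
Product: 16 methyl (4S,5R,8R,9S,13E)-15-hydroxyhalima-1(10),13-dien-18-oate
Conditions: NaOMe (0.3 equiv), MeOH, 60 °C
Reagents that add atoms: methanol CO
Why: Methoxide transesterification of the strained 11-membered allylic lactone releases O15 and gives the methyl ester; C4 is quaternary and H-5 is not acidic, so no centre can epimerise.

Step 10
Reactants: 16 methyl (4S,5R,8R,9S,13E)-15-hydroxyhalima-1(10),13-dien-18-oate
Product: 17 methyl (4S,5R,8R,9S,13S,14S)-13,14-epoxy-15-hydroxyhalim-1(10)-en-18-oate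
Conditions: Ti(OiPr)4 (10 mol %), L-(+)-DET (12 mol %), t-BuOOH (2 equiv), 4 Å MS, CH2Cl2, −20 °C
Reagents that add atoms: tert-butyl hydroperoxide CC(C)(C)OO
Why: Sharpless asymmetric epoxidation of the E allylic alcohol with L-(+)-diethyl tartrate gives the (13S,14S) trans-epoxide (the sense in which geraniol gives the 2S,3S epoxide), and the isolated C1=C10 alkene is inert to Ti/TBHP.

## Compound list

1 | 2-methylcyclohex-2-en-1-one | CC1=CCCCC1=O | starting material
2 | dimethylaluminium (3R)-2,3-dimethylcyclohex-1-en-1-olate | C[C@@H]1CCCC(O[Al](C)C)=C1C | intermediate (not isolated)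
3 | (2R,3R)-2-(1-hydroxyethyl)-2,3-dimethylcyclohexan-1-one (both carbinol epimers) | O=C1CCC[C@@H](C)[C@]1(C)C(C)O | intermediate
4 | (2S,3R)-2-ethenyl-2,3-dimethylcyclohexan-1-one | O=C1CCC[C@@H](C)[C@]1(C)C=C | intermediate
5 | potassium (5R,6S)-6-ethenyl-5,6-dimethylcyclohex-1-en-1-olate | [K+].[O-]C1=CCC[C@@H](C)[C@]1(C)C=C | intermediate (not isolated)
6 | (5R,6S)-6-ethenyl-5,6-dimethylcyclohex-1-en-1-yl trifluoromethanesulfonate | O=S(=O)(OC1=CCC[C@@H](C)[C@]1(C)C=C)C(F)(F)F | intermediate
7 | (5R,6S)-1,6-diethenyl-5,6-dimethylcyclohex-1-ene | C=CC1=CCC[C@@H](C)[C@]1(C)C=C | intermediate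
8 | ethyl acetoacetate | CCOC(=O)CC(C)=O | starting material
9 | tetramethylammonium (E)-enolate of ethyl acetoacetate | CCOC(=O)/C=C(\C)[O-].C[N+](C)(C)C | intermediate (not isolated)
10 | ethyl (2E)-3-{[(trifluoromethyl)sulfonyl]oxy}but-2-enoate | CCOC(=O)/C=C(\C)OS(=O)(=O)C(F)(F)F | intermediate
11 | 9-{2-[(1S,6R)-2-ethenyl-1,6-dimethylcyclohex-2-en-1-yl]ethyl}-9-borabicyclo[3.3.1]nonane | C=CC1=CCC[C@@H](C)[C@]1(C)CCB1C2CCCC1CCC2 | intermediate (not isolated)
12 | ethyl (2E)-5-[(1S,6R)-2-ethenyl-1,6-dimethylcyclohex-2-en-1-yl]-3-methylpent-2-enoate | C=CC1=CCC[C@@H](C)[C@]1(C)CC/C(C)=C/C(=O)OCC | intermediate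
13 | diisobutylaluminium (2E)-5-[(1S,6R)-2-ethenyl-1,6-dimethylcyclohex-2-en-1-yl]-3-methylpent-2-en-1-olate | C=CC1=CCC[C@@H](C)[C@]1(C)CC/C(C)=C/CO[Al](CC(C)C)CC(C)C | intermediate (not isolated)
14 | (2E)-5-[(1S,6R)-2-ethenyl-1,6-dimethylcyclohex-2-en-1-yl]-3-methylpent-2-en-1-yl 2-methylprop-2-enoate | C=CC1=CCC[C@@H](C)[C@]1(C)CC/C(C)=C/COC(=O)C(C)=C | intermediate
15 | (4S,5R,8R,9S,13E)-halima-1(10),13-dien-18,15-olide (bridged tricycle: Δ1(10)-octalin with an 11-membered lactone from C18 on C4 to O15) | O=C3[C@@]1(C)CCC=C2[C@H]1CC[C@@H](C)[C@]2(C)CC/C(C)=C/CO3 | intermediate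
16 | methyl (4S,5R,8R,9S,13E)-15-hydroxyhalima-1(10),13-dien-18-oate = methyl (1S,5S,6R,8aR)-5-[(3E)-5-hydroxy-3-methylpent-3-en-1-yl]-1,5,6-trimethyl-1,2,3,5,6,7,8,8a-octahydronaphthalene-1-carboxylate | COC(=O)[C@@]1(C)CCC=C2[C@H]1CC[C@@H](C)[C@]2(C)CC/C(C)=C/CO | intermediate
17 | methyl (4S,5R,8R,9S,13S,14S)-13,14-epoxy-15-hydroxyhalim-1(10)-en-18-oate (CNP0324371.1) | COC(=O)[C@@]1(C)CCC=C2[C@H]1CC[C@@H](C)[C@]2(C)CC[C@]1(C)O[C@H]1CO | target

## Summary

Total step count: 10. Longest linear sequence: 9 (steps 1–4 and 6–10; step 5 is the one-step side branch).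

Three steps most likely to fail:

Step 8 (tethered cycloaddition). The risks are slow closure of the 11-membered ring, oligomerisation, and the exo mode, which would give the C4 epimer. The fallback sets out from 12 and comes back at 16. An intermolecular MeAlCl2-promoted Diels–Alder reaction of 12 with methyl methacrylate (CH2Cl2, −40 → 0 °C) is run instead; attack anti to the pseudoaxial C9 methyl with the ester endo gives 15-ethyl 18-methyl (4S,5R,8R,9S,13E)-halima-1(10),13-diene-15,18-dioate F2. DIBAL-H at −78 °C then reduces only the unhindered conjugated ethyl ester and gives 16.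

Step 2 (dehydration of a hindered aldol next to a quaternary carbon). The risks are retro-aldol cleavage and rearrangement. The fallback sets out from 1 and comes back at 4. The same copper-catalysed methyl addition is run, but enolate 2 (activated with MeLi) is added in Michael fashion to phenyl vinyl sulfoxide to give (2S,3R)-2,3-dimethyl-2-[2-(phenylsulfinyl)ethyl]cyclohexan-1-one F1. Thermal syn-elimination of the sulfoxide (PhMe, 110 °C) then gives 4.

Step 6 (selective hydroboration and coupling of a base-sensitive β-triflyloxy enoate). The fallback sets out from 7 and comes back at 12. The same adduct 11 is not cross-coupled but added by copper-catalysed syn conjugate addition to ethyl but-2-ynoate (CuOAc, P(OPh)3, t-BuOK, then a proton source). This gives 12 directly with the same E geometry (no new compound, F0).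

Further compounds
F1 | step 2 | (2S,3R)-2,3-dimethyl-2-[2-(phenylsulfinyl)ethyl]cyclohexan-1-one | O=C1CCC[C@@H](C)[C@]1(C)CCS(=O)c1ccccc1
F0 | step 6 | none | none
F2 | step 8 | 15-ethyl 18-methyl (4S,5R,8R,9S,13E)-halima-1(10),13-diene-15,18-dioate | COC(=O)[C@@]1(C)CCC=C2[C@H]1CC[C@@H](C)[C@]2(C)CC/C(C)=C/C(=O)OCC
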